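**Retrosynthetic overview** (labdane numbering C1–C20 for the decalin atoms)

1. Target 19 ← diol 18 ← diester 17 (acetylation, ester reduction); the 12E diene comes from a but-2-ynyl group (hydrozirconation/Negishi coupling), and the C8=C17 methylidene from the C8 ketone 13 (Wittig).
2. Ketone 13 ← α-ketol 12 (samarium diiodide deoxygenation; C9 equilibrated next to the ketone).
3. Key disconnection: C5–C10 and C7–C8 of 12 are cut together, giving the acyclic, achiral 9. Ring A (C1–C5, C10) closes first, ring B (C5–C10) second, in one reductive operation.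
4. Enabling feature: ring B consists of two three-carbon acceptor units, the enal C5=C6–C7H=O and the alkenyl nitrile C10=C9–C8≡N. Their β-carbons C5 and C10 become the ring-fusion bond, and their carbonyl-level carbons C7 and C8 (C8 is the sp2 carbon that carries the exocyclic methylene in 19) become the second bond. Quaternary C4 (gem-diester, later both CH2OAc groups) and the C1–C3 tether hold the two units in place.
5. 9 ← dimethyl malonate, 5-chloropentan-2-one, diethyl (cyanomethyl)phosphonate, 1-bromobut-2-yne and prop-2-ynal (alkylations, Horner–Wadsworth–Emmons, Michael addition).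

Key step: step 5

Remark: the sense of induction of the C2-symmetric titanocene in step 5 cannot be predicted with certainty; the enantiomer to be used is the one that leads to the (8aS) series.

**Step 1**
Reactants: 1 diethyl (cyanomethyl)phosphonate; 2 1-bromobut-2-yne
Product: 3 diethyl (1-cyanopent-3-yn-1-yl)phosphonate
Conditions: NaH, THF, 0 °C to rt (1 in excess)
Reagents that add atoms: none
Why: SN2 alkylation of the phosphonate-stabilised carbanion with the propargylic bromide, with excess 1 to suppress dialkylation; the stereocentre formed is racemic and disappears in step 2.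

**Step 2**
Reactants: 3 diethyl (1-cyanopent-3-yn-1-yl)phosphonate; 4 5-chloropentan-2-one
Product: 5 2-(but-2-yn-1-yl)-6-chloro-3-methylhex-2-enenitrile (E/Z mixture)
Conditions: NaH, DME, 0 °C to 65 °C
Reagents that add atoms: none
Why: Horner–Wadsworth–Emmons olefination of the methyl ketone with the α-substituted cyanomethylphosphonate should give the tetrasubstituted α,β-unsaturated nitrile; its E/Z ratio is irrelevant because both alkene carbons are rehybridised in step 5.

**Step 3**
Reactants: 5 2-(but-2-yn-1-yl)-6-chloro-3-methylhex-2-enenitrile; 6 dimethyl malonate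
Product: 7 dimethyl 2-(5-cyano-4-methylnon-4-en-7-yn-1-yl)propanedioate
Conditions: NaH, NaI (cat.), DMF, 60 °C (6 in excess)
Reagents that add atoms: none
Why: malonic ester alkylation (SN2 after in situ Finkelstein exchange of the primary chloride); the hindered tetrasubstituted alkenyl nitrile is a poor Michael acceptor for the malonate anion, and no stereocentre is formed.

**Step 4**
Reactants: 7 dimethyl 2-(5-cyano-4-methylnon-4-en-7-yn-1-yl)propanedioate; 8 prop-2-ynal
Product: 9 dimethyl 2-(5-cyano-4-methylnon-4-en-7-yn-1-yl)-2-[(1E)-3-oxoprop-1-en-1-yl]propanedioate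
Conditions: DABCO (10 mol %), CH2Cl2, 0 °C to rt
Reagents that add atoms: none
Why: amine-catalysed Michael addition of the tertiary malonate C–H to the ynal should create quaternary C4 (not a stereocentre, two identical esters) and the thermodynamically preferred (E)-enal.

**Step 5**
Reactants: 9 dimethyl 2-(5-cyano-4-methylnon-4-en-7-yn-1-yl)-2-[(1E)-3-oxoprop-1-en-1-yl]propanedioate
Product: 12 dimethyl (4aR,5S,7R,8aS)-5-(but-2-yn-1-yl)-7-hydroxy-4a-methyl-6-oxodecahydronaphthalene-1,1-dicarboxylate, via aldehyde–nitrile 10 (not isolated), via hydroxy imine 11 (not isolated)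
Conditions: the appropriate enantiomer of [ethane-1,2-diylbis(η5-4,5,6,7-tetrahydroinden-1-yl)]TiCl2 (20 mol %), Zn dust, 2,4,6-collidine hydrochloride, THF, 0.01 M, 40 °C; then 1 M HCl
Reagents that add atoms: water, O
Why: Proposed new method: trivalent titanium (from the chiral titanocene dichloride and Zn) should reduce the enal to a titanium-bound allyl radical that attacks C10 of the alkenyl nitrile through C5 (6-exo-trig, ring A); after protonation the freed C7 aldehyde is reduced to a titanium ketyl that adds to the nitrile carbon C8 (6-exo-dig, ring B), and the N-titanated imine is hydrolysed to the C8 ketone on work-up. The closest known reaction types are the titanocene-catalysed reductive umpolung coupling of enones with acrylonitriles and the titanocene-catalysed ketone–nitrile cyclisation to α-hydroxy ketones (also known in enantioselective form with ansa-titanocenes), here run in tandem on one substrate with an aldehyde and a tetrasubstituted acceptor. Ring A should close through a chair in which the C6 chain on C5 and the nitrile-bearing C9 on C10 are equatorial and the C10 methyl is axial, which gives the trans relation of H-5 and CH3-20 needed for the trans-decalin, helped by the Thorpe–Ingold effect of the C4 gem-diester; the absolute sense at C5/C10 is to be set by the C2-symmetric ansa-ligand on the titanium that carries the dienolate radical. C9 is protonated without control but becomes epimerisable once C8 is a ketone and is corrected in step 6, and the C7 carbinol centre (equatorial OH drawn) is removed in step 6. The step needs cross-selectivity (enal reduced, nitrile as acceptor), secured by the easier reduction of the enal and the polarity match of the nucleophilic allyl radical with the electron-poor alkene, and 6-exo closure of ring B, secured by the 1,6-relation of C7 and C8 that the first bond creates.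

**Step 6**
Reactants: 12 dimethyl (4aR,5S,7R,8aS)-5-(but-2-yn-1-yl)-7-hydroxy-4a-methyl-6-oxodecahydronaphthalene-1,1-dicarboxylate
Product: 13 dimethyl (4aR,5S,8aS)-5-(but-2-yn-1-yl)-4a-methyl-6-oxodecahydronaphthalene-1,1-dicarboxylate
Conditions: SmI2, THF–MeOH, −78 °C; then NaOMe (cat.), MeOH, rt
Reagents that add atoms: none
Why: samarium diiodide cleaves the C–O bond α to the ketone (known reductive deoxygenation of α-ketols); catalytic methoxide should then equilibrate C9 next to the C8 ketone to the more stable epimer with the equatorial side chain, which is the configuration of the target.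

**Step 7**
Reactants: 13 dimethyl (4aR,5S,8aS)-5-(but-2-yn-1-yl)-4a-methyl-6-oxodecahydronaphthalene-1,1-dicarboxylate
Product: 14 dimethyl (4aS,5R,8aS)-5-(but-2-yn-1-yl)-4a-methyl-6-methylidenedecahydronaphthalene-1,1-dicarboxylate
Conditions: Ph3PCH3Br, KOtBu, toluene, 80 °C
Reagents that add atoms: methyltriphenylphosphonium bromide, C[P+](c1ccccc1)(c1ccccc1)c1ccccc1.[Br-]
Why: Wittig methylenation of the hindered C8 ketone installs the exocyclic C8=C17 bond; C9 stays at its thermodynamic configuration under the basic conditions (the descriptors change only because the CIP priorities change).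

**Step 8**
Reactants: 14 dimethyl (4aS,5R,8aS)-5-(but-2-yn-1-yl)-4a-methyl-6-methylidenedecahydronaphthalene-1,1-dicarboxylate; 15 bromoethene
Product: 17 dimethyl (4aS,5R,8aS)-4a-methyl-6-methylidene-5-[(2E)-3-methylpenta-2,4-dien-1-yl]decahydronaphthalene-1,1-dicarboxylate, via alkenylzirconocene chloride 16 (not isolated)
Conditions: Cp2Zr(H)Cl, THF, 40 °C; then ZnCl2 (30 mol %), Pd(PPh3)4 (5 mol %), rt
Reagents that add atoms: none
Why: hydrozirconation (syn addition, with zirconium moving to the less hindered, methyl-bearing alkyne carbon on equilibration) followed by palladium-catalysed Negishi coupling with retention should give the 12E diene; the 1,1-disubstituted exocyclic alkene reacts much more slowly than the alkyne.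

**Step 9**
Reactants: 17 dimethyl (4aS,5R,8aS)-4a-methyl-6-methylidene-5-[(2E)-3-methylpenta-2,4-dien-1-yl]decahydronaphthalene-1,1-dicarboxylate
Product: 18 [(4aS,5R,8aS)-4a-methyl-6-methylidene-5-[(2E)-3-methylpenta-2,4-dien-1-yl]decahydronaphthalene-1,1-diyl]dimethanol
Conditions: LiAlH4, THF, 0 °C to rt
Reagents that add atoms: none
Why: hydride reduction of both neopentyl esters to the 1,3-diol; the diene and the exocyclic alkene are inert, and C4 remains non-stereogenic.

**Step 10**
Reactants: 18 [(4aS,5R,8aS)-4a-methyl-6-methylidene-5-[(2E)-3-methylpenta-2,4-dien-1-yl]decahydronaphthalene-1,1-diyl]dimethanol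
Product: 19 [(4aS,5R,8aS)-4a-methyl-6-methylidene-5-[(2E)-3-methylpenta-2,4-dien-1-yl]decahydronaphthalene-1,1-diyl]bis(methylene) diacetate (the target)
Conditions: Ac2O, pyridine, DMAP (cat.), CH2Cl2, rt
Reagents that add atoms: acetic anhydride, CC(=O)OC(C)=O
Why: DMAP-catalysed acylation of both primary alcohols gives the target without touching any stereocentre.

**Compound list**

1 | diethyl (cyanomethyl)phosphonate | N#CCP(=O)(OCC)OCC | starting material
2 | 1-bromobut-2-yne | CC#CCBr | starting material
3 | diethyl (1-cyanopent-3-yn-1-yl)phosphonate (racemic) | CCOP(=O)(OCC)C(C#N)CC#CC | intermediate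
4 | 5-chloropentan-2-one | CC(=O)CCCCl | starting material
5 | 2-(but-2-yn-1-yl)-6-chloro-3-methylhex-2-enenitrile (E/Z mixture) | CC#CCC(C#N)=C(C)CCCCl | intermediate
6 | dimethyl malonate | COC(=O)CC(=O)OC | starting material
7 | dimethyl 2-(5-cyano-4-methylnon-4-en-7-yn-1-yl)propanedioate (E/Z mixture at the nitrile alkene) | COC(=O)C(CCCC(C)=C(C#N)CC#CC)C(=O)OC | intermediate
8 | prop-2-ynal | C#CC=O | starting material
9 | dimethyl 2-(5-cyano-4-methylnon-4-en-7-yn-1-yl)-2-[(1E)-3-oxoprop-1-en-1-yl]propanedioate | COC(=O)C(/C=C/C=O)(CCCC(C)=C(C#N)CC#CC)C(=O)OC | intermediate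
10 | dimethyl (2S,3R)-3-(1-cyanopent-3-yn-1-yl)-3-methyl-2-(2-oxoethyl)cyclohexane-1,1-dicarboxylate (epimers at the cyano-bearing carbon; not isolated) | CC#CCC(C#N)[C@]1(C)CCCC(C(=O)OC)(C(=O)OC)[C@H]1CC=O | intermediate
11 | dimethyl (4aR,5S,7R,8aS)-5-(but-2-yn-1-yl)-7-hydroxy-6-imino-4a-methyldecahydronaphthalene-1,1-dicarboxylate (not isolated) | CC#CC[C@@H]1C(=N)[C@H](O)C[C@@H]2C(C(=O)OC)(C(=O)OC)CCC[C@@]12C | intermediate
12 | dimethyl (4aR,5S,7R,8aS)-5-(but-2-yn-1-yl)-7-hydroxy-4a-methyl-6-oxodecahydronaphthalene-1,1-dicarboxylate | CC#CC[C@@H]1C(=O)[C@H](O)C[C@@H]2C(C(=O)OC)(C(=O)OC)CCC[C@@]12C | intermediate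
13 | dimethyl (4aR,5S,8aS)-5-(but-2-yn-1-yl)-4a-methyl-6-oxodecahydronaphthalene-1,1-dicarboxylate | CC#CC[C@@H]1C(=O)CC[C@@H]2C(C(=O)OC)(C(=O)OC)CCC[C@@]12C | intermediate
14 | dimethyl (4aS,5R,8aS)-5-(but-2-yn-1-yl)-4a-methyl-6-methylidenedecahydronaphthalene-1,1-dicarboxylate | CC#CC[C@@H]1C(=C)CC[C@@H]2C(C(=O)OC)(C(=O)OC)CCC[C@@]12C | intermediate
15 | bromoethene (vinyl bromide) | C=CBr | starting material
16 | chloridobis(cyclopentadienyl)[(2E)-alkenyl]zirconium, the (E)-but-2-en-2-yl zirconocene chloride of 14 with Zr on C13 trans to C11 (not isolated) | C/C(=C\C[C@@H]1C(=C)CC[C@@H]2C(C(=O)OC)(C(=O)OC)CCC[C@@]12C)[Zr](Cl)(C3C=CC=C3)C3C=CC=C3 | intermediate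
17 | dimethyl (4aS,5R,8aS)-4a-methyl-6-methylidene-5-[(2E)-3-methylpenta-2,4-dien-1-yl]decahydronaphthalene-1,1-dicarboxylate | C=C/C(C)=C/C[C@@H]1C(=C)CC[C@@H]2C(C(=O)OC)(C(=O)OC)CCC[C@@]12C | intermediate
18 | [(4aS,5R,8aS)-4a-methyl-6-methylidene-5-[(2E)-3-methylpenta-2,4-dien-1-yl]decahydronaphthalene-1,1-diyl]dimethanol | C=C/C(C)=C/C[C@@H]1C(=C)CC[C@@H]2C(CO)(CO)CCC[C@@]12C | intermediate
19 | [(4aS,5R,8aS)-4a-methyl-6-methylidene-5-[(2E)-3-methylpenta-2,4-dien-1-yl]decahydronaphthalene-1,1-diyl]bis(methylene) diacetate (ent-labda-8(17),12E,14-triene-18,19-diyl diacetate) | C=C/C(C)=C/C[C@@H]1C(=C)CC[C@@H]2C(COC(C)=O)(COC(C)=O)CCC[C@@]12C | target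

**Totals**

Total step count: 10. Longest linear sequence: 10 steps (from 1).

**Steps most likely to fail**

1. Step 5 (proposed new method). What may go wrong:
   - over-reduction or reductive dimerisation of the enal before the slow attack on the tetrasubstituted alkenyl nitrile;
   - simple reduction of the C7 aldehyde instead of ketyl addition to the nitrile;
   - insufficient enantiofacial discrimination by the titanocene.

   Fallback with known chemistry, setting out from 9 and coming back at 13: reductive hydrocyclisation of 9 with SmI2/HMPA/t-BuOH in THF at −78 °C (electrohydrocyclisation-type β,β-coupling of two Michael acceptors) to the racemic trans aldehyde–nitrile F1. Then NaBH4 in MeOH gives the racemic alcohol F2, and I2/PPh3/imidazole gives the racemic iodide F3. Slow addition of Bu3SnH/AIBN in benzene at 80 °C brings about 6-exo radical cyclisation onto the nitrile; aqueous acetic acid hydrolyses the imine and NaOMe/MeOH equilibrates C9, giving the racemic ketone F4. F4 is resolved by preparative chromatography on a chiral stationary phase to give 13.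

2. Step 2. What may go wrong: sluggish addition of the hindered α-branched phosphonate carbanion to the ketone, with competing enolisation and cyclisation of the chloroketone to a cyclopropyl ketone.

   Fallback, setting out from 1, 4 and 2 and coming back at 5: Horner–Wadsworth–Emmons reaction of 4 with unsubstituted 1 (NaH, THF) to 6-chloro-3-methylhex-2-enenitrile F5. γ-Deprotonation with LDA at −78 °C and α-alkylation with 2 give the deconjugated nitrile F6. DBU in MeCN then moves the double bond back into conjugation to give 5.

3. Step 8. What may go wrong: incomplete regiochemical equilibration of the alkenylzirconium species, hydride attack on the methyl esters, and protonation of the alkenyl–metal during the zirconium-to-palladium relay.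

   Fallback, setting out from 14 and coming back at 17: copper-catalysed syn-hydroboration of the alkyne (CuCl, NaOtBu, Xantphos, B2pin2, MeOH, THF; boron to the less hindered methyl-bearing carbon) to the alkenyl boronate F7, which is purified. Suzuki–Miyaura coupling of F7 with 15 (Pd(PPh3)4, aqueous K3PO4, THF) then gives 17.

**Further compounds**

F1 | step 5 | racemic dimethyl (2S*,3R*)-3-(1-cyanopent-3-yn-1-yl)-3-methyl-2-(2-oxoethyl)cyclohexane-1,1-dicarboxylate (racemate of 10, one enantiomer drawn) | CC#CCC(C#N)[C@]1(C)CCCC(C(=O)OC)(C(=O)OC)[C@H]1CC=O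
F2 | step 5 | racemic dimethyl (2S*,3R*)-3-(1-cyanopent-3-yn-1-yl)-2-(2-hydroxyethyl)-3-methylcyclohexane-1,1-dicarboxylate (one enantiomer drawn) | CC#CCC(C#N)[C@]1(C)CCCC(C(=O)OC)(C(=O)OC)[C@H]1CCO
F3 | step 5 | racemic dimethyl (2S*,3R*)-3-(1-cyanopent-3-yn-1-yl)-2-(2-iodoethyl)-3-methylcyclohexane-1,1-dicarboxylate (one enantiomer drawn) | CC#CCC(C#N)[C@]1(C)CCCC(C(=O)OC)(C(=O)OC)[C@H]1CCI
F4 | step 5 | racemic dimethyl (4aR*,5S*,8aS*)-5-(but-2-yn-1-yl)-4a-methyl-6-oxodecahydronaphthalene-1,1-dicarboxylate (racemate of 13, one enantiomer drawn) | CC#CC[C@@H]1C(=O)CC[C@@H]2C(C(=O)OC)(C(=O)OC)CCC[C@@]12C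
F5 | step 2 | 6-chloro-3-methylhex-2-enenitrile (E/Z mixture) | CC(CCCCl)=CC#N
F6 | step 2 | 2-(but-2-yn-1-yl)-6-chloro-3-methylidenehexanenitrile (racemic) | CC#CCC(C#N)C(=C)CCCCl
F7 | step 8 | dimethyl (4aS,5R,8aS)-4a-methyl-6-methylidene-5-[(2Z)-3-(4,4,5,5-tetramethyl-1,3,2-dioxaborolan-2-yl)but-2-en-1-yl]decahydronaphthalene-1,1-dicarboxylate | C/C(=C\C[C@@H]1C(=C)CC[C@@H]2C(C(=O)OC)(C(=O)OC)CCC[C@@]12C)B3OC(C)(C)C(C)(C)O3
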